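I cannot take the ratio of isomer of the product A to target at 25 s in the new flask from a reading, because the earliest one, in the blue run at 0.667 min, comes later.

in all of them: starting material 0.20 M
- blue: reagent 0.20 M; run made earlier
- violet: reagent 0.80 M; run made earlier
- flask: reagent 0.400 M; time 15 min

| run | time / min | isomer of the product A / % | target / % | starting material / % |
|---|---|---|---|---|
| blue | 0.667 | 1 | 2 | 90 |
| blue | 1.00 | 2 | 2 | 85 |
| blue | 1.50 | 5 | 5 | 83 |
| blue | 2.50 | 5 | 9 | 72 |
| blue | 4.00 | 6 | 9 | 63 |
| blue | 6.00 | 9 | 10 | 57 |
| blue | 10.0 | 12 | 7 | 47 |
| violet | 1.33 | 10 | 11 | 53 |
| violet | 2.50 | 14 | 15 | 34 |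
| violet | 4.00 | 15 | 13 | 26 |
| violet | 5.00 | 17 | 11 | 21 |
| violet | 6.00 | 18 | 13 | 19 |
| violet | 8.00 | 14 | 12 | 14 |
| violet | 10.0 | 16 | 8 | 10 |

(readings scatter by 1.5 percentage points)

- ratio of isomer of the product A to target at 25 s
- ratio of isomer of the product A to target at 2.5 min
- ratio of isomer of the product A to target at 15 min

- steps that have been proposed: starting material + reagent -> intermediate + by-product; intermediate <-> target; intermediate <-> isomer of the product A; target + by-product -> side product; target <-> isomer of the product B; 2 reagent -> homo dimer

So I follow one molecule. Starting material meets reagent and becomes the intermediate, which is not measured, and the intermediate has two exits, to target and to isomer of the product A. A first-order rate constant is a chance per unit time, so two competing exits give odds equal to the ratio of their constants. Reagent stands in neither exit's equation, so I take the odds to be the same in the flask as in the blue run.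

But target may move on, by the proposed steps, to isomer of the product B and side product, and neither is read, so later ratios can overstate the odds. The violet run at 1.33 min shows how much can hide: 47.0% of the starting material charged has gone, and 26.0% of the charge stands in nothing that is read. Counting none of that as target's gives 0.909, and counting the whole of it gives 0.270.

I take the earliest blue reading as the fork ratio, the selectivity factor at the intermediate: isomer of the product A formed per target formed, 0.500, which lies lower than the first of these figures and higher than the second . It is rough, since the scatter is 1.5 percentage points, but it sends about a third of the molecules to isomer of the product A. I expect this value at 25 s.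

At 2.5 min I have readings from both runs, and the flask's charge of reagent is more than the blue run's and less than the violet run's , so I average their two ratios and get 0.744. For 15 min I pool the readings of both runs from 4.00 min onward, which gives 1.29.

The forecast, holding that “the split is kinetic and independent of reagent”, gives 0.8, 0.9 and 2.6, which differs from my figures. The flask gives 0.501, 0.830 and 1.01, so my late figure stands too high.

    starting material + reagent → intermediate + by-product (k = 0.0140 M⁻¹ s⁻¹)
    intermediate ⇌ target (K = 13.0, k = 0.0160 s⁻¹)
    intermediate ⇌ isomer of the product A (K = 2.60, k = 0.00730 s⁻¹)
    target + by-product → side product (k = 0.0500 M⁻¹ s⁻¹)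
    target ⇌ isomer of the product B (K = 2.00, k = 0.0120 s⁻¹)
    2 reagent → homo dimer (k = 0.00490 M⁻¹ s⁻¹)

Reagent stands in neither exit of the intermediate in these equations, so I carry the fork ratio to the neighbouring flask with 0.16 M of reagent and again expect 0.500 at 25 s. That neighbour gives 0.498, and the one with 1.6 M gives 0.513. Later the two part: at 2.5 min they stand at 0.748 and 1.05. At 15 min the neighbour with 0.16 M stands at 0.860, with 49.2% of its starting material still there.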